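**Retrosynthetic overview**

- The route rests on C3 of ring C (the O1–C2–C3–C4–C4a–C8a dihydropyran). C3 carries ring B and the two methylene arms C2 and C4, so before ring A is attached it is the prochiral carbon of a 2-arylpropane-1,3-diol.
- A lipase acetylates one enantiotopic CH2OH arm of that diol; the acetylated arm becomes C2 and the free arm becomes C4.
- C4–C4a is made by Negishi coupling of the derived alkylzinc iodide with a ring A aryl bromide. O1–C2 is then closed by an intramolecular Mitsunobu reaction.
- The diol comes from malonate arylation and reduction of a bromochromene, itself made from 4-bromoresorcinol by a propargyl ether Claisen cascade. The ring A bromide comes from 3,5-dimethoxyphenol by lithiation/prenylation between the methoxy groups and ortho-bromination.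
- Ring order: rings A and B are bought as arenes, ring D (the 2,2-dimethylpyran on ring B) closes first (step 8), ring C closes last (step 15).

Key step: step 11

Assumption: the lipase is taken to acetylate the pro-S hydroxymethyl arm of the diol, giving the (S)-monoacetate. The sense must be confirmed by chiral HPLC and chemical correlation before the material is carried on; the fallback to step 11 covers the opposite sense.

Remark on protecting groups: the ring B phenol is carried as its triisopropylsilyl ether, because an aryl tert-butyldimethylsilyl ether would not be expected to survive the carbonate methanolysis of step 14. The ring A phenol is carried as an acetate so that it is released in the same operation as the side-chain alcohol.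

**Ring A fragment**

Step 1
Reactants: 1 3,5-dimethoxyphenol
Product: 2 (3,5-dimethoxyphenoxy)triisopropylsilane
Conditions: i-Pr3SiCl, imidazole, DMF, 25 °C
Reagents that add atoms: triisopropylsilyl chloride, CC(C)[Si](Cl)(C(C)C)C(C)C
Why: Imidazole-promoted O-silylation of a phenol; the bulky silyl ether is a poor directing group and shields its two ortho positions in the next step.

Step 2
Reactants: 2 (3,5-dimethoxyphenoxy)triisopropylsilane; 3 1-bromo-3-methylbut-2-ene (prenyl bromide)
Product: 5 [3,5-dimethoxy-4-(3-methylbut-2-en-1-yl)phenoxy]triisopropylsilane, via aryllithium 4 (not isolated)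
Conditions: n-BuLi, THF, 0 °C → 25 °C; then 3, −78 °C → 25 °C
Reagents that add atoms: none
Why: Directed ortho-metalation should place lithium between the two methoxy groups (cooperative coordination, the positions next to the silyl ether being blocked by its bulk), and the aryllithium is then alkylated at the primary allylic carbon in an SN2 reaction.

Step 3
Reactants: 5 [3,5-dimethoxy-4-(3-methylbut-2-en-1-yl)phenoxy]triisopropylsilane
Product: 6 3,5-dimethoxy-4-(3-methylbut-2-en-1-yl)phenol
Conditions: Bu4NF, AcOH, THF, 0 °C → 25 °C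
Reagents that add atoms: none
Why: Fluoride-mediated cleavage of an aryl silyl ether, buffered with acetic acid, which leaves the methyl ethers and the prenyl group alone.

Step 4
Reactants: 6 3,5-dimethoxy-4-(3-methylbut-2-en-1-yl)phenol
Product: 7 2-bromo-3,5-dimethoxy-4-(3-methylbut-2-en-1-yl)phenol
Conditions: NBS (1.0 equiv), CH2Cl2, −78 °C
Reagents that add atoms: N-bromosuccinimide, O=C1CCC(=O)N1Br
Why: Electrophilic aromatic bromination; the two open ring positions are equivalent and ortho to the hydroxyl, and at low temperature the trioxygenated ring should react much faster than the trisubstituted prenyl alkene.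

Step 5
Reactants: 7 2-bromo-3,5-dimethoxy-4-(3-methylbut-2-en-1-yl)phenol
Product: 8 2-bromo-3,5-dimethoxy-4-(3-methylbut-2-en-1-yl)phenyl acetate
Conditions: Ac2O, pyridine, DMAP (cat.), CH2Cl2, 0 °C → 25 °C
Reagents that add atoms: acetic anhydride, CC(=O)OC(C)=O
Why: DMAP-catalysed O-acetylation; the acetate masks the acidic phenol during the organozinc coupling and leaves later together with the side-chain acetate.

**Ring B/D fragment and the prochiral diol**

Step 6
Reactants: 9 4-bromoresorcinol (4-bromobenzene-1,3-diol)
Product: 10 2-bromo-5-[(triisopropylsilyl)oxy]phenol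
Conditions: i-Pr3SiCl (1.0 equiv), imidazole, DMF, −20 °C → 0 °C
Reagents that add atoms: triisopropylsilyl chloride, CC(C)[Si](Cl)(C(C)C)C(C)C
Why: Kinetic monosilylation; the hydroxyl para to bromine is unhindered while the other is flanked by bromine, so the bulky chlorosilane should take the former, and the regioisomer and bis-ether are removed by chromatography.

Step 7
Reactants: 10 2-bromo-5-[(triisopropylsilyl)oxy]phenol; 11 3-chloro-3-methylbut-1-yne
Product: 12 {4-bromo-3-[(2-methylbut-3-yn-2-yl)oxy]phenoxy}triisopropylsilane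
Conditions: DBU, CuCl2·2H2O (cat.), MeCN, 0 °C
Reagents that add atoms: none
Why: Copper-catalysed propargylic O-alkylation of a phenol with a tertiary propargylic chloride, a mild method that tolerates ortho-substituted phenols and the aryl silyl ether.

Step 8
Reactants: 12 {4-bromo-3-[(2-methylbut-3-yn-2-yl)oxy]phenoxy}triisopropylsilane
Product: 15 [(8-bromo-2,2-dimethyl-2H-chromen-5-yl)oxy]triisopropylsilane, via allenylphenol 13 (not isolated), via ortho-quinone methide 14 (not isolated)
Conditions: o-xylene, 140 °C
Reagents that add atoms: none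
Why: Aryl propargyl ether Claisen rearrangement to the only free ortho carbon (the other bears bromine), enolization to the allenylphenol, 1,5-hydrogen shift and oxa-6π electrocyclization close ring D.

Step 9
Reactants: 15 [(8-bromo-2,2-dimethyl-2H-chromen-5-yl)oxy]triisopropylsilane; 16 diethyl malonate
Product: 17 diethyl 2-{2,2-dimethyl-5-[(triisopropylsilyl)oxy]-2H-chromen-8-yl}propanedioate
Conditions: Pd2(dba)3 (2 mol %), P(t-Bu)3·HBF4 (8 mol %), K3PO4, toluene, 80 °C
Reagents that add atoms: none
Why: Palladium-catalysed α-arylation of a malonate enolate with a bulky electron-rich phosphine, a known coupling for electron-rich ortho-substituted aryl bromides, with K3PO4 mild enough to spare the silyl ether.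

Step 10
Reactants: 17 diethyl 2-{2,2-dimethyl-5-[(triisopropylsilyl)oxy]-2H-chromen-8-yl}propanedioate
Product: 18 2-{2,2-dimethyl-5-[(triisopropylsilyl)oxy]-2H-chromen-8-yl}propane-1,3-diol
Conditions: LiAlH4, THF, −10 °C → 25 °C (ester added to the hydride)
Reagents that add atoms: none
Why: Hydride reduction of both esters to the 2-arylpropane-1,3-diol; inverse addition at low temperature limits enolization of the arylmalonate and the elimination that would follow.

Step 11
Reactants: 18 2-{2,2-dimethyl-5-[(triisopropylsilyl)oxy]-2H-chromen-8-yl}propane-1,3-diol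
Product: 19 (2S)-2-{2,2-dimethyl-5-[(triisopropylsilyl)oxy]-2H-chromen-8-yl}-3-hydroxypropyl acetate
Conditions: Burkholderia cepacia lipase (immobilised), vinyl acetate, t-BuOMe, 30 °C
Reagents that add atoms: vinyl acetate, C=COC(C)=O
Why: The active-site serine of the lipase is acetylated by vinyl acetate, which releases vinyl alcohol that tautomerizes to acetaldehyde and makes the transfer irreversible, and the acetyl-enzyme then passes the acetyl group to one hydroxymethyl arm of 18. The closest known reaction type is the lipase-catalysed enantiotopic monoacylation of 2-arylpropane-1,3-diols with vinyl acetate. No ring is closed and no skeletal bond is formed. The new stereocenter (the future C3) is set by the chiral enzyme pocket alone, which should seat the bicyclic aryl group in its large hydrophobic site and present only one of the two enantiotopic CH2OH groups to the acyl-serine; this is catalyst control on a prochiral substrate, drawn here for acylation of the pro-S arm. The step needs enantiotopic-group selectivity and mono- over diacylation: the first should be secured by the large size difference between the ring B/D bicycle and hydrogen at the prochiral carbon, the second by stopping near full conversion of 18, where the faster second acylation of the minor enantiomer should further raise the optical purity of 19.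

Step 12
Reactants: 19 (2S)-2-{2,2-dimethyl-5-[(triisopropylsilyl)oxy]-2H-chromen-8-yl}-3-hydroxypropyl acetate
Product: 20 (2R)-2-{2,2-dimethyl-5-[(triisopropylsilyl)oxy]-2H-chromen-8-yl}-3-iodopropyl acetate
Conditions: PPh3, I2, imidazole, CH2Cl2, 0 °C (19 used directly after isolation)
Reagents that add atoms: iodine, II
Why: Appel iodination, an SN2 displacement of the alkoxyphosphonium by iodide at the primary carbon, fast enough at 0 °C to outrun 1,3-acetyl migration between the arms; the stereocenter is not a reacting atom and its descriptor changes to R only through the priority rules.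

**Union, ring C closure and deprotection**

Step 13
Reactants: 20 (2R)-2-{2,2-dimethyl-5-[(triisopropylsilyl)oxy]-2H-chromen-8-yl}-3-iodopropyl acetate; 8 2-bromo-3,5-dimethoxy-4-(3-methylbut-2-en-1-yl)phenyl acetate
Product: 22 2-[(2R)-3-acetoxy-2-{2,2-dimethyl-5-[(triisopropylsilyl)oxy]-2H-chromen-8-yl}propyl]-3,5-dimethoxy-4-(3-methylbut-2-en-1-yl)phenyl acetate, via alkylzinc iodide 21 (not isolated)
Conditions: Zn dust (I2-activated), DMF, 25 °C; then 8, Pd2(dba)3 (2.5 mol %), SPhos (2-dicyclohexylphosphino-2',6'-dimethoxybiphenyl, 10 mol %), 45 °C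
Reagents that add atoms: none
Why: Zinc inserts into the primary C–I bond and the alkylzinc iodide undergoes Negishi sp3–sp2 coupling to form C4–C4a; the biaryl dialkylphosphine ligand is of the type known to couple primary alkylzinc iodides with doubly ortho-substituted aryl halides and to make reductive elimination faster than β-hydride elimination, while both acetates and the stereocenter β to zinc stay untouched.

Step 14
Reactants: 22 2-[(2R)-3-acetoxy-2-{2,2-dimethyl-5-[(triisopropylsilyl)oxy]-2H-chromen-8-yl}propyl]-3,5-dimethoxy-4-(3-methylbut-2-en-1-yl)phenyl acetate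
Product: 23 2-[(2R)-2-{2,2-dimethyl-5-[(triisopropylsilyl)oxy]-2H-chromen-8-yl}-3-hydroxypropyl]-3,5-dimethoxy-4-(3-methylbut-2-en-1-yl)phenol
Conditions: K2CO3, MeOH, 0 °C → 25 °C
Reagents that add atoms: none
Why: Base-catalysed methanolysis (transesterification) removes the aryl and the primary acetate in one operation, and the hindered aryl triisopropylsilyl ether is expected to survive these conditions.

Step 15
Reactants: 23 2-[(2R)-2-{2,2-dimethyl-5-[(triisopropylsilyl)oxy]-2H-chromen-8-yl}-3-hydroxypropyl]-3,5-dimethoxy-4-(3-methylbut-2-en-1-yl)phenol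
Product: 24 {[8-((3R)-5,7-dimethoxy-6-(3-methylbut-2-en-1-yl)chroman-3-yl)-2,2-dimethyl-2H-chromen-5-yl]oxy}triisopropylsilane
Conditions: PPh3, DIAD, THF, 0 °C → 25 °C
Reagents that add atoms: none
Why: Intramolecular Mitsunobu etherification in which the ring A phenol displaces the activated primary alcohol in a 6-exo-tet closure of ring C (O1–C2); C3 is next to the reacting carbon, not at it, so its configuration is kept.

Step 16
Reactants: 24 {[8-((3R)-5,7-dimethoxy-6-(3-methylbut-2-en-1-yl)chroman-3-yl)-2,2-dimethyl-2H-chromen-5-yl]oxy}triisopropylsilane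
Product: 25 Kanzonol I, 8-[(3R)-5,7-dimethoxy-6-(3-methylbut-2-en-1-yl)chroman-3-yl]-2,2-dimethyl-2H-chromen-5-ol
Conditions: Bu4NF, AcOH, THF, 0 °C
Reagents that add atoms: none
Why: Fluoride cleavage of the aryl silyl ether under acetic acid buffering releases the ring B phenol without acid or strong base acting on the chromene and prenyl groups.

**Compound list**

1 | 3,5-dimethoxyphenol | COc1cc(O)cc(OC)c1 | starting material
2 | (3,5-dimethoxyphenoxy)triisopropylsilane | COc1cc(OC)cc(O[Si](C(C)C)(C(C)C)C(C)C)c1 | intermediate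
3 | 1-bromo-3-methylbut-2-ene (prenyl bromide) | CC(C)=CCBr | starting material
4 | aryllithium: {2,6-dimethoxy-4-[(triisopropylsilyl)oxy]phenyl}lithium | [Li]c1c(OC)cc(O[Si](C(C)C)(C(C)C)C(C)C)cc1OC | intermediate
5 | [3,5-dimethoxy-4-(3-methylbut-2-en-1-yl)phenoxy]triisopropylsilane | COc1cc(O[Si](C(C)C)(C(C)C)C(C)C)cc(OC)c1CC=C(C)C | intermediate
6 | 3,5-dimethoxy-4-(3-methylbut-2-en-1-yl)phenol | COc1cc(O)cc(OC)c1CC=C(C)C | intermediate
7 | 2-bromo-3,5-dimethoxy-4-(3-methylbut-2-en-1-yl)phenol | COc1cc(O)c(Br)c(OC)c1CC=C(C)C | intermediate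
8 | 2-bromo-3,5-dimethoxy-4-(3-methylbut-2-en-1-yl)phenyl acetate | COc1cc(OC(C)=O)c(Br)c(OC)c1CC=C(C)C | intermediate
9 | 4-bromoresorcinol | Oc1ccc(Br)c(O)c1 | starting material
10 | 2-bromo-5-[(triisopropylsilyl)oxy]phenol | Oc1cc(O[Si](C(C)C)(C(C)C)C(C)C)ccc1Br | intermediate
11 | 3-chloro-3-methylbut-1-yne | CC(C)(Cl)C#C | starting material
12 | {4-bromo-3-[(2-methylbut-3-yn-2-yl)oxy]phenoxy}triisopropylsilane | C#CC(C)(C)Oc1cc(O[Si](C(C)C)(C(C)C)C(C)C)ccc1Br | intermediate
13 | allenylphenol: 6-bromo-2-(3-methylbuta-1,2-dien-1-yl)-3-[(triisopropylsilyl)oxy]phenol | CC(C)=C=Cc1c(O)c(Br)ccc1O[Si](C(C)C)(C(C)C)C(C)C | intermediate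
14 | ortho-quinone methide: 2-bromo-6-(3-methylbut-2-en-1-ylidene)-5-[(triisopropylsilyl)oxy]cyclohexa-2,4-dien-1-one | CC(C)=CC=C1C(=O)C(Br)=CC=C1O[Si](C(C)C)(C(C)C)C(C)C | intermediate
15 | [(8-bromo-2,2-dimethyl-2H-chromen-5-yl)oxy]triisopropylsilane | CC1(C)C=Cc2c(O[Si](C(C)C)(C(C)C)C(C)C)ccc(Br)c2O1 | intermediate
16 | diethyl malonate | CCOC(=O)CC(=O)OCC | starting material
17 | diethyl 2-{2,2-dimethyl-5-[(triisopropylsilyl)oxy]-2H-chromen-8-yl}propanedioate | CCOC(=O)C(C(=O)OCC)c1ccc(O[Si](C(C)C)(C(C)C)C(C)C)c2c1OC(C)(C)C=C2 | intermediate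
18 | 2-{2,2-dimethyl-5-[(triisopropylsilyl)oxy]-2H-chromen-8-yl}propane-1,3-diol | OCC(CO)c1ccc(O[Si](C(C)C)(C(C)C)C(C)C)c2c1OC(C)(C)C=C2 | intermediate
19 | (2S)-2-{2,2-dimethyl-5-[(triisopropylsilyl)oxy]-2H-chromen-8-yl}-3-hydroxypropyl acetate | OC[C@H](c1ccc(O[Si](C(C)C)(C(C)C)C(C)C)c2c1OC(C)(C)C=C2)COC(C)=O | intermediate
20 | (2R)-2-{2,2-dimethyl-5-[(triisopropylsilyl)oxy]-2H-chromen-8-yl}-3-iodopropyl acetate | IC[C@H](c1ccc(O[Si](C(C)C)(C(C)C)C(C)C)c2c1OC(C)(C)C=C2)COC(C)=O | intermediate
21 | alkylzinc iodide: [(2R)-3-acetoxy-2-{2,2-dimethyl-5-[(triisopropylsilyl)oxy]-2H-chromen-8-yl}propyl]zinc iodide | I[Zn]C[C@H](c1ccc(O[Si](C(C)C)(C(C)C)C(C)C)c2c1OC(C)(C)C=C2)COC(C)=O | intermediate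
22 | 2-[(2R)-3-acetoxy-2-{2,2-dimethyl-5-[(triisopropylsilyl)oxy]-2H-chromen-8-yl}propyl]-3,5-dimethoxy-4-(3-methylbut-2-en-1-yl)phenyl acetate | COc1cc(OC(C)=O)c(C[C@H](c2ccc(O[Si](C(C)C)(C(C)C)C(C)C)c3c2OC(C)(C)C=C3)COC(C)=O)c(OC)c1CC=C(C)C | intermediate
23 | 2-[(2R)-2-{2,2-dimethyl-5-[(triisopropylsilyl)oxy]-2H-chromen-8-yl}-3-hydroxypropyl]-3,5-dimethoxy-4-(3-methylbut-2-en-1-yl)phenol | COc1cc(O)c(C[C@H](c2ccc(O[Si](C(C)C)(C(C)C)C(C)C)c3c2OC(C)(C)C=C3)CO)c(OC)c1CC=C(C)C | intermediate
24 | {[8-((3R)-5,7-dimethoxy-6-(3-methylbut-2-en-1-yl)chroman-3-yl)-2,2-dimethyl-2H-chromen-5-yl]oxy}triisopropylsilane | COc1cc2c(c(OC)c1CC=C(C)C)C[C@H](c1ccc(O[Si](C(C)C)(C(C)C)C(C)C)c3c1OC(C)(C)C=C3)CO2 | intermediate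
25 | Kanzonol I, 8-[(3R)-5,7-dimethoxy-6-(3-methylbut-2-en-1-yl)chroman-3-yl]-2,2-dimethyl-2H-chromen-5-ol | COc1cc2c(c(OC)c1CC=C(C)C)C[C@H](c1ccc(O)c3c1OC(C)(C)C=C3)CO2 | target

**Step count**

Total: 16 steps. Longest linear sequence: 11 steps (steps 6–16, from 9 to 25); the ring A branch (steps 1–5) joins at step 13.

**Steps most likely to fail**

1. Step 13 (Negishi coupling). Oxidative addition and transmetalation at the electron-rich, doubly ortho-substituted bromide may be slow. The alkylzinc reagent may then be lost by protonation, or the alkylpalladium intermediate may undergo β-hydride elimination, which would give reduced arene and could erode the optical purity by reinsertion. The fallback reverses the polarity of the C4–C4a bond formation and sets out from bromophenol 7 and iodide 20. Phenol 7 would be converted with MOMCl and i-Pr2NEt into 2-bromo-3,5-dimethoxy-1-(methoxymethoxy)-4-(3-methylbut-2-en-1-yl)benzene F1. Magnesium insertion (Mg turnings, LiCl, THF) would give the aryl Grignard reagent [2,4-dimethoxy-6-(methoxymethoxy)-3-(3-methylbut-2-en-1-yl)phenyl]magnesium bromide F2. Copper-catalysed alkylation of F2 with the primary iodide 20 (Li2CuCl4 cat., THF/NMP, −20 °C → 0 °C), conditions under which esters are tolerated, would give the coupled acetate F3. Methanolysis (K2CO3, MeOH) would give the alcohol F4, and dilute HCl in MeOH would remove the methoxymethyl group, which returns to the route at 23.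

2. Step 11 (lipase desymmetrization). The ortho-alkoxy bicyclic aryl group may sit poorly in the enzyme pocket, so that the two hydroxymethyl arms are told apart weakly or in the opposite sense, or the diacetate may build up. The fallback sets out from diol 18, which would be peracetylated (Ac2O, pyridine) to the diacetate 2-{2,2-dimethyl-5-[(triisopropylsilyl)oxy]-2H-chromen-8-yl}propane-1,3-diyl diacetate F5. One enantiotopic ester of F5 would then be hydrolysed by a serine hydrolase (the same lipase or porcine pancreatic lipase) in pH 7 phosphate buffer with a co-solvent. Hydrolysis removes the acetyl group from the arm that the acylation mode esterifies, so the two modes give mirror-image monoacetates; whichever mode and enzyme delivers the (S)-monoacetate is used, and the route is rejoined at 19.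

3. Step 9 (malonate arylation). Oxidative addition at the electron-rich ortho-alkoxy bromide may be sluggish and the catalyst may be lost to protodebromination, or the stabilized malonate enolate may transmetalate and reductively eliminate poorly. The fallback sets out from bromochromene 15. The Reformatsky reagent bromo(2-ethoxy-2-oxoethyl)zinc F6, made from ethyl bromoacetate and zinc, would be coupled with 15 under palladium catalysis (Pd2(dba)3, P(t-Bu)3·HBF4, THF, 25 °C) to give ethyl 2-{2,2-dimethyl-5-[(triisopropylsilyl)oxy]-2H-chromen-8-yl}acetate F7. Claisen-type C-ethoxycarbonylation of F7 with diethyl carbonate (NaH, THF, reflux) would return to the route at malonate 17.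

**Further compounds**

F1 | step 13 | 2-bromo-3,5-dimethoxy-1-(methoxymethoxy)-4-(3-methylbut-2-en-1-yl)benzene | COCOc1cc(OC)c(CC=C(C)C)c(OC)c1Br
F2 | step 13 | [2,4-dimethoxy-6-(methoxymethoxy)-3-(3-methylbut-2-en-1-yl)phenyl]magnesium bromide | COCOc1cc(OC)c(CC=C(C)C)c(OC)c1[Mg]Br
F3 | step 13 | (2R)-3-[2,4-dimethoxy-6-(methoxymethoxy)-3-(3-methylbut-2-en-1-yl)phenyl]-2-{2,2-dimethyl-5-[(triisopropylsilyl)oxy]-2H-chromen-8-yl}propyl acetate | COCOc1cc(OC)c(CC=C(C)C)c(OC)c1C[C@H](c1ccc(O[Si](C(C)C)(C(C)C)C(C)C)c2c1OC(C)(C)C=C2)COC(C)=O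
F4 | step 13 | (2R)-3-[2,4-dimethoxy-6-(methoxymethoxy)-3-(3-methylbut-2-en-1-yl)phenyl]-2-{2,2-dimethyl-5-[(triisopropylsilyl)oxy]-2H-chromen-8-yl}propan-1-ol | COCOc1cc(OC)c(CC=C(C)C)c(OC)c1C[C@H](c1ccc(O[Si](C(C)C)(C(C)C)C(C)C)c2c1OC(C)(C)C=C2)CO
F5 | step 11 | 2-{2,2-dimethyl-5-[(triisopropylsilyl)oxy]-2H-chromen-8-yl}propane-1,3-diyl diacetate | CC(=O)OCC(COC(C)=O)c1ccc(O[Si](C(C)C)(C(C)C)C(C)C)c2c1OC(C)(C)C=C2
F6 | step 9 | bromo(2-ethoxy-2-oxoethyl)zinc | CCOC(=O)C[Zn]Br
F7 | step 9 | ethyl 2-{2,2-dimethyl-5-[(triisopropylsilyl)oxy]-2H-chromen-8-yl}acetate | CCOC(=O)Cc1ccc(O[Si](C(C)C)(C(C)C)C(C)C)c2c1OC(C)(C)C=C2
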